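The product we count is monomer in chains, shared among the chains begun, so for this flask we ask how long growth actually runs.

free monomer 0.074 M; initiator 0.37 mM; time 30 min

    free monomer + initiator → living end + monomer in chains (k1 = 0.022 L mol⁻¹ s⁻¹)
    free monomer → uncatalysed product (k2 = 8.9 × 10⁻⁵ s⁻¹)
    free monomer + living end → monomer in chains + living end, rate k3*[living end]*[free monomer] (k3 = 1.6 L mol⁻¹ s⁻¹)

- the average divides the monomer in chains by the number of chains begun, living and dead together
- run time (flask): 30 min

* average number of monomer units in a chain (chains begun, living or dead) at 30 min
* part of the free monomer that has reacted at 30 min

At the starting free monomer, the initiator has a mean lifetime of about 10.2 min. With the whole initiator charge as living ends, free monomer has a mean lifetime by growth of about 28.2 min, and by the uncatalysed path alone of about 187 min. Because initiation is quicker than growth, we treat it as a start-up delay and then count the living ends as the initiator charge, which makes the loss of free monomer pseudo-first-order. We carry 0.702: the growth exposure, meaning the growth constant times the initiator charge times the run time less the start-up time. Beside it the uncatalysed path has 0.160, the constant times the run time. The free monomer left is the exponential of minus their sum, so our reckoning for this flask has 57.8% reacted. The growth exposure's share of that, over 0.350 mM of chains begun, gives a chain length of 99.4.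

Now we turn the settings of this flask by hand, one at a time, with the others held. In our reckoning, more free monomer shortens the start-up time and puts more monomer on the same chains, so chain length rises with it. More initiator raises the growth exposure in proportion, so the reacted part rises, while the added chains hold chain length down. A longer run adds to the growth exposure and to the uncatalysed path's term.

The forecast gives a chain length of 103 and 57% reacted, holding that “propagation on those living ends consumes a bit over half the monomer”.

The flask gives 103 and 57.1%, so the forecast held. At 30.0 min free monomer in this flask has a half-life of 22 min by growth, shorter than 130 min by the uncatalysed path, and the rate of growth stands to the rate of the uncatalysed path at 5.9 to one. With 1.5 × 10⁻⁴ M of initiator, the neighbour's exposure falls from 0.702 to 0.285, which gives 35.9% reacted and a chain length of 120; that flask gives 35.9% and 122.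

Its constants are assumed; no experiment stands behind them.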